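The route rests on cutting ring A away from the C4 carbonyl and from O1 at the same time. C8a–O1 and C4–C4a sit on adjacent ring A carbons, with the C5 oxygen on the other side of C4a. That is the pattern left when a carboxylate adds to a 3-alkoxyaryne and the acyl group then shifts from oxygen to the neighbouring aryl anion. The key step therefore delivers the complete 2-hydroxy-4,6-dioxygenated aryl ketone in one operation from 3,5-bis(methoxymethoxy)benzyne and an acid that already holds the (S)-configured C3 with its aryl group, its oxygen and C2, masked as an acetonide. Acidic unmasking and a Mitsunobu closure of O1–C2 finish the pyranone ring.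

Key step: step 14

Remark: Ar = 2,4-dimethoxy-3-(3-methylbut-2-en-1-yl)phenyl. C3 of the target is (S); the hydroxymethyl group takes the geometric place of the mandelate hydrogen but outranks the aryl group in the CIP order, so the (R)-mandelate is the enantiomer required.

Step 1
Reactants: 1 1,3-dimethoxybenzene; 2 prenyl bromide (1-bromo-3-methylbut-2-ene)
Product: 4 1,3-dimethoxy-2-(3-methylbut-2-en-1-yl)benzene, via 2,6-dimethoxyphenyllithium 3 (not isolated)
Conditions: n-BuLi, THF, 0 °C → rt; then CuI (10 mol %), 2, −20 °C → rt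
Reagents that add atoms: none
Why: Directed ortho-metalation between the two methoxy groups gives the C2 aryllithium, and its copper-assisted SN2 alkylation with the primary allylic bromide should install the prenyl group with linear regiochemistry.

Step 2
Reactants: 4 1,3-dimethoxy-2-(3-methylbut-2-en-1-yl)benzene
Product: 5 1-bromo-2,4-dimethoxy-3-(3-methylbut-2-en-1-yl)benzene
Conditions: NBS (1.0 equiv), MeCN, 0 °C, dark
Reagents that add atoms: N-bromosuccinimide, O=C1CCC(=O)N1Br
Why: Electrophilic aromatic bromination; C4 is ortho to one methoxy group and para to the other and is more nucleophilic than the trisubstituted alkene, so one equivalent of NBS should brominate the ring only, and C4 and C6 are equivalent.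

Step 3
Reactants: 5 1-bromo-2,4-dimethoxy-3-(3-methylbut-2-en-1-yl)benzene; 6 diethyl oxalate
Product: 8 ethyl 2-Ar-2-oxoacetate, via aryllithium 7 (not isolated)
Conditions: n-BuLi, THF, −78 °C; cannulate into 6 (3 equiv), THF, −78 °C; aq NH4Cl
Reagents that add atoms: none
Why: Bromine–lithium exchange followed by inverse addition to excess oxalate is a nucleophilic acyl substitution that stops at the keto ester because the chelated tetrahedral lithium alkoxide survives until the quench.

Step 4
Reactants: 8 ethyl 2-Ar-2-oxoacetate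
Product: 9 ethyl (R)-2-Ar-2-hydroxyacetate
Conditions: RuCl(p-cymene)[(S,S)-TsDPEN] (1 mol %), HCO2H/Et3N (5:2), DMF, 25 °C
Reagents that add atoms: none
Why: Noyori-type asymmetric transfer hydrogenation of an aryl ketone; the (S,S) ligand delivers hydride to the face that gives (S)-1-arylethanols, which for the glyoxylate (ester outranking aryl) corresponds to the (R)-mandelate, and the outer-sphere Ru–H/N–H mechanism leaves the alkene alone.

Step 5
Reactants: 9 ethyl (R)-2-Ar-2-hydroxyacetate
Product: 10 (R)-2-Ar-2-hydroxyacetic acid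
Conditions: LiOH·H2O, THF/H2O, 0 °C; then 1 M HCl to pH 3, 0 °C
Reagents that add atoms: lithium hydroxide, [Li+].[OH-]
Why: Ester saponification at 0 °C, under which the carbinol hydrogen is not removed, so the configuration should be kept.

Step 6
Reactants: 10 (R)-2-Ar-2-hydroxyacetic acid
Product: 12 (2R,5R)-2-tert-butyl-5-Ar-1,3-dioxolan-4-one (tert-butyl and Ar cis), via bis(trimethylsilyl) derivative 11 (not isolated)
Conditions: TMSCl, Et3N, CH2Cl2, 0 °C → rt, filter; then t-BuCHO, TMSOTf (5 mol %), CH2Cl2, −78 °C; crystallise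
Reagents that add atoms: pivalaldehyde, CC(C)(C)C=O
Why: Silyl-mediated acetalisation of the bis-silylated hydroxy acid with an aldehyde runs under kinetic control at −78 °C, so the existing C5 centre should set the acetal centre cis, and hot Brønsted acid that could ionise the electron-rich benzylic C–O bond is avoided.

Step 7
Reactants: 12 (2R,5R)-2-tert-butyl-5-Ar-1,3-dioxolan-4-one
Product: 14 (2R,5S)-2-tert-butyl-5-Ar-5-(hydroxymethyl)-1,3-dioxolan-4-one, via lithium enolate 13 (not isolated)
Conditions: LiN(i-Pr)2, THF, −78 °C; CH2O (gas, from cracked paraformaldehyde), −78 °C; aq NH4Cl, −78 °C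
Reagents that add atoms: formaldehyde, C=O
Why: Aldol addition of the dioxolanone enolate to monomeric formaldehyde with self-regeneration of the stereocentre; the tert-butyl group on the acetal carbon blocks one face, so the hydroxymethyl group should enter trans to it, in the place of the former hydrogen, and set the quaternary centre.

Step 8
Reactants: 14 (2R,5S)-2-tert-butyl-5-Ar-5-(hydroxymethyl)-1,3-dioxolan-4-one
Product: 15 methyl (S)-2-Ar-2,3-dihydroxypropanoate
Conditions: NaOMe (0.2 equiv), MeOH, 0 °C; then AcOH (0.2 equiv)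
Reagents that add atoms: methanol, CO
Why: Methoxide-catalysed transesterification opens the acylal and the hemiacetal loses pivalaldehyde; the quaternary centre has no α-hydrogen and cannot epimerise.

Step 9
Reactants: 15 methyl (S)-2-Ar-2,3-dihydroxypropanoate
Product: 16 methyl (S)-4-Ar-2,2-dimethyl-1,3-dioxolane-4-carboxylate
Conditions: 2,2-dimethoxypropane, PPTS (10 mol %), acetone, rt
Reagents that add atoms: 2,2-dimethoxypropane, COC(C)(C)OC
Why: Acid-catalysed transketalisation ties the tertiary and the primary hydroxyl into a five-membered acetonide; doing it on the ester excludes competing dioxolanone formation with a free carboxyl group.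

Step 10
Reactants: 16 methyl (S)-4-Ar-2,2-dimethyl-1,3-dioxolane-4-carboxylate
Product: 17 (S)-4-Ar-2,2-dimethyl-1,3-dioxolane-4-carboxylic acid
Conditions: LiOH·H2O, THF/MeOH/H2O, 40 °C; then 1 M HCl to pH 4, 0 °C
Reagents that add atoms: lithium hydroxide, [Li+].[OH-]
Why: Saponification of the methyl ester; the acetonide is stable to base and should survive the brief cold acidification.

Step 11
Reactants: 18 phloroglucinol
Product: 19 3,5-bis(methoxymethoxy)phenol
Conditions: MOMCl (2.1 equiv), i-Pr2NEt, DMF, 0 °C → rt; chromatography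
Reagents that add atoms: chloromethyl methyl ether, COCCl
Why: Williamson-type O-alkylation with a limited amount of MOMCl should give the bis-ether as the main statistical product, with mono- and tris-ethers separable and recyclable.

Step 12
Reactants: 19 3,5-bis(methoxymethoxy)phenol
Product: 20 2-bromo-3,5-bis(methoxymethoxy)phenol
Conditions: NBS (1.0 equiv), i-Pr2NH (10 mol %), CH2Cl2, −78 → 0 °C
Reagents that add atoms: N-bromosuccinimide, O=C1CCC(=O)N1Br
Why: Amine-catalysed ortho-selective electrophilic bromination of a phenol; the N-bromoamine hydrogen-bonded to the hydroxyl should deliver bromine to C2, between OH and one MOM ether, and not to the more crowded C4 between the two MOM ethers.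

Step 13
Reactants: 20 2-bromo-3,5-bis(methoxymethoxy)phenol
Product: 24 3,5-bis(methoxymethoxy)-2-(trimethylsilyl)phenyl trifluoromethanesulfonate, via silyl ether 21 (not isolated), via aryllithium 22 (not isolated), via lithium phenoxide 23 (not isolated)
Conditions: (Me3Si)2NH, THF, 65 °C, evaporate; n-BuLi, THF, −78 °C; PhNTf2, −78 °C → rt; aq NH4Cl
Reagents that add atoms: hexamethyldisilazane, C[Si](C)(C)N[Si](C)(C)C; N-phenylbis(trifluoromethanesulfonimide), O=S(=O)(N(c1ccccc1)S(=O)(=O)C(F)(F)F)C(F)(F)F
Why: O-silylation, then bromine–lithium exchange triggers the anionic 1,3-shift of silicon from oxygen to carbon (retro-Brook rearrangement), and the lithium phenoxide is triflated with PhNTf2, a reagent that leaves MOM ethers intact.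

Step 14
Reactants: 17 (S)-4-Ar-2,2-dimethyl-1,3-dioxolane-4-carboxylic acid; 24 3,5-bis(methoxymethoxy)-2-(trimethylsilyl)phenyl trifluoromethanesulfonate
Product: 28 (S)-[4-Ar-2,2-dimethyl-1,3-dioxolan-4-yl][2-hydroxy-4,6-bis(methoxymethoxy)phenyl]methanone, via cesium carboxylate 25 (not isolated), via aryne 26 (not isolated), via aryl anion 27 (not isolated)
Conditions: Cs2CO3 (0.5 equiv), MeOH, rt, evaporate, dry; then 24 (1.5 equiv, in portions), CsF (3 equiv), THF, 110 °C, sealed tube; aq NH4Cl
Reagents that add atoms: none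
Why: Fluoride attacks silicon of 24 and triflate leaves to give aryne 26; carboxylate 25 adds through oxygen to the aryne carbon remote from the adjacent MOM ether (the future C8a), and the aryl anion 27 at the future C4a attacks its own ester carbonyl through a four-membered transition state, so the acyl group moves from oxygen to carbon and the C8a phenoxide is released. The closest known reaction type is the fluoride-induced insertion of arynes into the C–O bond of carboxylic acids, which gives ortho-hydroxyaryl ketones. No ring is closed and no stereocentre is formed; the quaternary centre has no hydrogen and none of its bonds takes part, so its configuration should be kept. The step needs regioselective addition and an acyl shift that is faster than protonation of the aryl anion. The first is secured by the C5 MOM ether beside the aryne, which distorts the triple bond so that the remote carbon is the electrophilic one and stabilises the developing charge next to it inductively; the second by the dry, preformed cesium salt in THF, which leaves no acidic proton at hand.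

Step 15
Reactants: 28 (S)-[4-Ar-2,2-dimethyl-1,3-dioxolan-4-yl][2-hydroxy-4,6-bis(methoxymethoxy)phenyl]methanone
Product: 29 (S)-2-Ar-2,3-dihydroxy-1-(2,4,6-trihydroxyphenyl)propan-1-one
Conditions: HCl (1.25 M in MeOH), 0 → 40 °C
Reagents that add atoms: none
Why: Acid-catalysed acetal solvolysis in methanol should remove both MOM ethers and the acetonide; the prenyl group lies between two methyl ethers with no free phenol to cyclise onto, and the adjacent ketone disfavours ionisation at the quaternary centre.

Step 16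
Reactants: 29 (S)-2-Ar-2,3-dihydroxy-1-(2,4,6-trihydroxyphenyl)propan-1-one
Product: 30 (3S)-3-Ar-3,5,7-trihydroxy-2,3-dihydro-4H-chromen-4-one (CNP0269650.2)
Conditions: PPh3 (1.3 equiv), DIAD (1.3 equiv), THF (0.01 M), 0 °C → rt
Reagents that add atoms: none
Why: Mitsunobu cyclodehydration; the primary alcohol is activated as its alkoxyphosphonium salt and displaced by an ortho phenoxide in a 6-exo-tet closure of O1–C2, the two ortho hydroxyls being equivalent by symmetry, and no bond at C3 is broken, so the (S) configuration should be kept.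

Compound list
1 | 1,3-dimethoxybenzene | COc1cccc(OC)c1 | starting material
2 | prenyl bromide (1-bromo-3-methylbut-2-ene) | CC(C)=CCBr | starting material
3 | 2,6-dimethoxyphenyllithium | [Li]c1c(OC)cccc1OC | intermediate
4 | 1,3-dimethoxy-2-(3-methylbut-2-en-1-yl)benzene | COc1cccc(OC)c1CC=C(C)C | intermediate
5 | 1-bromo-2,4-dimethoxy-3-(3-methylbut-2-en-1-yl)benzene | COc1ccc(Br)c(OC)c1CC=C(C)C | intermediate
6 | diethyl oxalate | CCOC(=O)C(=O)OCC | starting material
7 | [2,4-dimethoxy-3-(3-methylbut-2-en-1-yl)phenyl]lithium | [Li]c1ccc(OC)c(CC=C(C)C)c1OC | intermediate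
8 | ethyl 2-[2,4-dimethoxy-3-(3-methylbut-2-en-1-yl)phenyl]-2-oxoacetate | CCOC(=O)C(=O)c1ccc(OC)c(CC=C(C)C)c1OC | intermediate
9 | ethyl (R)-2-[2,4-dimethoxy-3-(3-methylbut-2-en-1-yl)phenyl]-2-hydroxyacetate | CCOC(=O)[C@H](O)c1ccc(OC)c(CC=C(C)C)c1OC | intermediate
10 | (R)-2-[2,4-dimethoxy-3-(3-methylbut-2-en-1-yl)phenyl]-2-hydroxyacetic acid | OC(=O)[C@H](O)c1ccc(OC)c(CC=C(C)C)c1OC | intermediate
11 | trimethylsilyl (R)-2-[2,4-dimethoxy-3-(3-methylbut-2-en-1-yl)phenyl]-2-(trimethylsilyloxy)acetate | C[Si](C)(C)OC(=O)[C@H](O[Si](C)(C)C)c1ccc(OC)c(CC=C(C)C)c1OC | intermediate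
12 | (2R,5R)-2-tert-butyl-5-[2,4-dimethoxy-3-(3-methylbut-2-en-1-yl)phenyl]-1,3-dioxolan-4-one (cis) | CC(C)(C)[C@H]1OC(=O)[C@@H](c2ccc(OC)c(CC=C(C)C)c2OC)O1 | intermediate
13 | lithium (2R)-2-tert-butyl-5-[2,4-dimethoxy-3-(3-methylbut-2-en-1-yl)phenyl]-1,3-dioxol-4-olate | CC(C)(C)[C@H]1OC(O[Li])=C(c2ccc(OC)c(CC=C(C)C)c2OC)O1 | intermediate
14 | (2R,5S)-2-tert-butyl-5-[2,4-dimethoxy-3-(3-methylbut-2-en-1-yl)phenyl]-5-(hydroxymethyl)-1,3-dioxolan-4-one | CC(C)(C)[C@H]1OC(=O)[C@@](CO)(c2ccc(OC)c(CC=C(C)C)c2OC)O1 | intermediate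
15 | methyl (S)-2-[2,4-dimethoxy-3-(3-methylbut-2-en-1-yl)phenyl]-2,3-dihydroxypropanoate | COC(=O)[C@](CO)(O)c1ccc(OC)c(CC=C(C)C)c1OC | intermediate
16 | methyl (S)-4-[2,4-dimethoxy-3-(3-methylbut-2-en-1-yl)phenyl]-2,2-dimethyl-1,3-dioxolane-4-carboxylate | COC(=O)[C@]1(c2ccc(OC)c(CC=C(C)C)c2OC)COC(C)(C)O1 | intermediate
17 | (S)-4-[2,4-dimethoxy-3-(3-methylbut-2-en-1-yl)phenyl]-2,2-dimethyl-1,3-dioxolane-4-carboxylic acid | COc1ccc([C@@]2(C(=O)O)COC(C)(C)O2)c(OC)c1CC=C(C)C | intermediate
18 | phloroglucinol | Oc1cc(O)cc(O)c1 | starting material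
19 | 3,5-bis(methoxymethoxy)phenol | COCOc1cc(O)cc(OCOC)c1 | intermediate
20 | 2-bromo-3,5-bis(methoxymethoxy)phenol | COCOc1cc(O)c(Br)c(OCOC)c1 | intermediate
21 | [2-bromo-3,5-bis(methoxymethoxy)phenoxy]trimethylsilane | COCOc1cc(O[Si](C)(C)C)c(Br)c(OCOC)c1 | intermediate
22 | [2,4-bis(methoxymethoxy)-6-(trimethylsilyloxy)phenyl]lithium | COCOc1cc(O[Si](C)(C)C)c([Li])c(OCOC)c1 | intermediate
23 | lithium 3,5-bis(methoxymethoxy)-2-(trimethylsilyl)phenolate | COCOc1cc(O[Li])c([Si](C)(C)C)c(OCOC)c1 | intermediate
24 | 3,5-bis(methoxymethoxy)-2-(trimethylsilyl)phenyl trifluoromethanesulfonate | COCOc1cc(OCOC)c([Si](C)(C)C)c(OS(=O)(=O)C(F)(F)F)c1 | intermediate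
25 | cesium (S)-4-[2,4-dimethoxy-3-(3-methylbut-2-en-1-yl)phenyl]-2,2-dimethyl-1,3-dioxolane-4-carboxylate | [Cs+].COc1ccc([C@@]2(C(=O)[O-])COC(C)(C)O2)c(OC)c1CC=C(C)C | intermediate
26 | 3,5-bis(methoxymethoxy)benzyne (1,2-didehydro-3,5-bis(methoxymethoxy)benzene) | COCOC1=CC#CC(OCOC)=C1 | intermediate
27 | cesium aryl anion of the 3,5-bis(methoxymethoxy)phenyl ester of 17, carbanion at the ring carbon between the ester oxygen and a MOM ether | [Cs+].COc1ccc([C@@]2(C(=O)Oc3cc(OCOC)cc(OCOC)[c-]3)COC(C)(C)O2)c(OC)c1CC=C(C)C | intermediate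
28 | (S)-[4-[2,4-dimethoxy-3-(3-methylbut-2-en-1-yl)phenyl]-2,2-dimethyl-1,3-dioxolan-4-yl][2-hydroxy-4,6-bis(methoxymethoxy)phenyl]methanone | COc1ccc([C@@]2(C(=O)c3c(O)cc(OCOC)cc3OCOC)COC(C)(C)O2)c(OC)c1CC=C(C)C | intermediate
29 | (S)-2-[2,4-dimethoxy-3-(3-methylbut-2-en-1-yl)phenyl]-2,3-dihydroxy-1-(2,4,6-trihydroxyphenyl)propan-1-one | COc1ccc([C@](O)(CO)C(=O)c2c(O)cc(O)cc2O)c(OC)c1CC=C(C)C | intermediate
30 | (3S)-3-[2,4-dimethoxy-3-(3-methylbut-2-en-1-yl)phenyl]-3,5,7-trihydroxy-2,3-dihydro-4H-chromen-4-one (CNP0269650.2) | COc1ccc([C@]2(O)COc3cc(O)cc(O)c3C2=O)c(OC)c1CC=C(C)C | target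

Total step count: 16. Longest linear sequence: 13 steps (steps 1–10, then 14–16); the silyl triflate branch (steps 11–13) joins at step 14.

Steps most likely to fail

Step 14 (key step). The aryl anion may be protonated before the acyl group shifts, which stops at the aryl ester. The hindered carboxylate may also add so slowly that the aryne is consumed by self-reaction, by an ene reaction at the prenyl alkene, or by O-arylation of the product phenoxide. The fallback makes ring A the nucleophile, using known carbonyl addition chemistry; it sets out from ester 16 and comes back at pentaol 29. Ester 16 is reduced with i-Bu2AlH (CH2Cl2, −78 °C) to (S)-4-Ar-2,2-dimethyl-1,3-dioxolane-4-carbaldehyde F1. Phloroglucinol 18 is fully protected (NaH, excess MOMCl, DMF) to 1,3,5-tris(methoxymethoxy)benzene F2, which n-BuLi (THF, 0 °C) lithiates between two MOM ethers to [2,4,6-tris(methoxymethoxy)phenyl]lithium F3. Addition of F3 to F1 at −78 °C should give [(4S)-4-Ar-2,2-dimethyl-1,3-dioxolan-4-yl][2,4,6-tris(methoxymethoxy)phenyl]methanol F4, both carbinol epimers being usable. Dess–Martin oxidation then gives (S)-[4-Ar-2,2-dimethyl-1,3-dioxolan-4-yl][2,4,6-tris(methoxymethoxy)phenyl]methanone F5. Methanolic HCl as in step 15 removes the three MOM groups and the acetonide to give 29; the symmetry of the aryl ring makes regiochemistry irrelevant.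

Step 16. The unhindered para hydroxyl may undergo intermolecular etherification, the three phenols may consume the betaine, and displacement at the neopentyl-type carbon may be slow. Closure through the tertiary hydroxyl to an epoxide would be harmless, since phenoxide opening at its CH2 terminus leads to the same compound. The fallback closes the ring while only one phenol is free; it sets out from 28 and comes back at target 30. Aqueous acetic acid (AcOH/H2O 4:1, 40 °C) should remove only the acetonide and give (S)-2-Ar-2,3-dihydroxy-1-[2-hydroxy-4,6-bis(methoxymethoxy)phenyl]propan-1-one F6. PPh3/DIAD (THF, 0 °C) should close it to (S)-3-Ar-3-hydroxy-5,7-bis(methoxymethoxy)chroman-4-one F7. Brief treatment with HCl in MeOH at rt, stopped before dehydration towards the isoflavone can set in, then removes the MOM ethers to give 30.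

Step 7. Enolate 13 may decompose before it is trapped, formaldehyde may oligomerise before it reacts, and facial control may be incomplete with the ortho-substituted aryl group. The fallback is a Mukaiyama-type aldol in aqueous medium; it sets out from 12 and comes back at 14. Dioxolanone 12 is converted with LiN(i-Pr)2 and TMSCl (THF, −78 °C) into the silyl ketene acetal (2R)-2-tert-butyl-5-Ar-4-(trimethylsilyloxy)-1,3-dioxole F8. F8 is treated with aqueous formaldehyde and Yb(OTf)3 (10 mol %) in THF/H2O at rt, and should again react on the face away from the tert-butyl group to give 14.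

Further compounds
F1 | step 14 | (S)-4-[2,4-dimethoxy-3-(3-methylbut-2-en-1-yl)phenyl]-2,2-dimethyl-1,3-dioxolane-4-carbaldehyde | COc1ccc([C@@]2(C=O)COC(C)(C)O2)c(OC)c1CC=C(C)C
F2 | step 14 | 1,3,5-tris(methoxymethoxy)benzene | COCOc1cc(OCOC)cc(OCOC)c1
F3 | step 14 | [2,4,6-tris(methoxymethoxy)phenyl]lithium | [Li]c1c(OCOC)cc(OCOC)cc1OCOC
F4 | step 14 | [(4S)-4-[2,4-dimethoxy-3-(3-methylbut-2-en-1-yl)phenyl]-2,2-dimethyl-1,3-dioxolan-4-yl][2,4,6-tris(methoxymethoxy)phenyl]methanol (carbinol epimers) | COc1ccc([C@@]2(C(O)c3c(OCOC)cc(OCOC)cc3OCOC)COC(C)(C)O2)c(OC)c1CC=C(C)C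
F5 | step 14 | (S)-[4-[2,4-dimethoxy-3-(3-methylbut-2-en-1-yl)phenyl]-2,2-dimethyl-1,3-dioxolan-4-yl][2,4,6-tris(methoxymethoxy)phenyl]methanone | COc1ccc([C@@]2(C(=O)c3c(OCOC)cc(OCOC)cc3OCOC)COC(C)(C)O2)c(OC)c1CC=C(C)C
F6 | step 16 | (S)-2-[2,4-dimethoxy-3-(3-methylbut-2-en-1-yl)phenyl]-2,3-dihydroxy-1-[2-hydroxy-4,6-bis(methoxymethoxy)phenyl]propan-1-one | COc1ccc([C@](O)(CO)C(=O)c2c(O)cc(OCOC)cc2OCOC)c(OC)c1CC=C(C)C
F7 | step 16 | (S)-3-[2,4-dimethoxy-3-(3-methylbut-2-en-1-yl)phenyl]-3-hydroxy-5,7-bis(methoxymethoxy)chroman-4-one | COc1ccc([C@]2(O)COc3cc(OCOC)cc(OCOC)c3C2=O)c(OC)c1CC=C(C)C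
F8 | step 7 | (2R)-2-tert-butyl-5-[2,4-dimethoxy-3-(3-methylbut-2-en-1-yl)phenyl]-4-(trimethylsilyloxy)-1,3-dioxole | CC(C)(C)[C@H]1OC(O[Si](C)(C)C)=C(c2ccc(OC)c(CC=C(C)C)c2OC)O1
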